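**Strategy.** In the 3-hydroxy ε-ring (ring carbons C1–C6) the oxygen on C3 and the chain carbon C7 on C6 are cis, so they can be joined as a lactone spanning the cyclohexene: a 2-oxabicyclo[2.2.2]oct-5-en-3-one. This bicycle is disconnected by a retro-[4+2] into flat 3-bromo-4-methyl-2H-pyran-2-one and isobutene. One enantioselective inverse-demand Diels–Alder reaction then forms C1–C6 and C2–C3, closes the carbocycle and the O3–C7 bridge, fixes both stereocentres and leaves the alkene at C4=C5. Radical debromination, reduction to the lactol and Wittig chemistry with commercial polyene building blocks complete the all-E chain.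

Key step: step 3

Remark: carotenoid numbering is used (ring C1 = CMe2, C2 = CH2, C3 = CHOH, C4=C5, C6 bearing C7); the target is the all-E (3S,6R) isomer, (3S,6R)-3-hydroxy-8'-apo-ε-caroten-8'-al, in which O3 and C7 are cis.

**Step 1**
Reactants: 1 ethyl 3-methylbut-2-enoate; 2 N,N-dimethylformamide dimethyl acetal
Product: 4 4-methyl-2H-pyran-2-one, via dienamino ester 3 (not isolated)
Conditions: 2 (2.5 equiv), neat, 130 °C, MeOH distilled off; volatiles removed; then AcOH, aq. H2SO4, 100 °C
Reagents that add atoms: water, O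
Why: Vinylogous aminomethylenation of a γ-methyl group by the amide acetal gives the push–pull dienamine, which in aqueous acid isomerises about C2=C3, is hydrolysed at the enamine and lactonises with loss of ethanol to the pyranone (amide-acetal condensation followed by acid lactonisation).

**Step 2**
Reactants: 4 4-methyl-2H-pyran-2-one
Product: 6 3-bromo-4-methyl-2H-pyran-2-one, via dibromide 5 (not isolated)
Conditions: Br2 (1.05 equiv), CH2Cl2, dark, −78 → 0 °C; then Et3N (1.5 equiv), 0 °C → rt
Reagents that add atoms: bromine, BrBr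
Why: Electrophilic bromine should attack C3, where the resulting cation is delocalised over C4 and C6, and Et3N then removes the acidic H3 with loss of bromide (bromination–dehydrobromination, as known for the parent 2H-pyran-2-one).

**Step 3**
Reactants: 6 3-bromo-4-methyl-2H-pyran-2-one; 7 isobutene
Product: 8 (1S,4S)-4-bromo-5,8,8-trimethyl-2-oxabicyclo[2.2.2]oct-5-en-3-one
Conditions: 7 (15 equiv, condensed in), 1-(2-methylphenyl)-3,3-diphenyltetrahydro-1H,3H-pyrrolo[1,2-c][1,3,2]oxazaborole (20 mol%, antipode giving the (1S,4S) lactone) activated with HN(SO2CF3)2 (18 mol%), CH2Cl2, −40 °C, closed vessel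
Reagents that add atoms: none
Why: Proposed new method: the cationic boron Lewis acid binds the lactone carbonyl of 6 at the lone pair on the ring-oxygen side (the other is screened by C3–Br) and lowers the diene LUMO, so that in a concerted but asynchronous inverse-electron-demand Diels–Alder reaction the nucleophilic CH2 of 7 bonds to pyranone C6 (target C3) slightly ahead of the bond from the cation-stabilising CMe2 carbon to pyranone C3 (target C6). The closest known reaction types are the thermal or high-pressure cycloadditions of 3-bromo-2H-pyran-2-ones with alkenes that give isolable bridged lactones, chiral-Lewis-acid cycloadditions of 2-pyranones with vinyl ethers, and oxazaborolidinium-catalysed enantioselective cycloadditions of singly coordinating unsaturated esters with unactivated 1,1-disubstituted alkenes; the enantioselective union of a bromopyranone with isobutene is not known. The cyclohexene ring closes by suprafacial [4+2] bonding at both diene termini (C2–C3 and C1–C6), and the same two bonds convert the pyranone ester into the second ring, the O3–C7 lactone bridge of the 2-oxabicyclo[2.2.2]octenone. The two bridgehead stereocentres are tied to each other by the bridge, so only their common absolute sense is open; it is decided by which face of the bound pyranone the aryl groups of the catalyst leave free, cannot be predicted with confidence, and is set by using the catalyst enantiomer that furnishes (1S,4S)-8. Regioselectivity follows from the polarisation of the activated pyranone (C6 electrophilic, C3 enolate-like) and of isobutene (tertiary cation character at CMe2), endo/exo selectivity does not arise because both substituents on the alkene carbon are methyl, and the low temperature keeps the adduct from extruding CO2 and disfavours stepwise ene and [2+2] side paths.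

**Step 4**
Reactants: 8 (1S,4S)-4-bromo-5,8,8-trimethyl-2-oxabicyclo[2.2.2]oct-5-en-3-one
Product: 9 (1S,4R)-5,8,8-trimethyl-2-oxabicyclo[2.2.2]oct-5-en-3-one
Conditions: Bu3SnH (1.3 equiv), azobis(isobutyronitrile) (10 mol%), PhH, 80 °C
Reagents that add atoms: none
Why: Radical chain dehalogenation gives a bridgehead radical that the bicycle holds pyramidal, so hydrogen is delivered with retention and C6 keeps the configuration set in step 3.

**Step 5**
Reactants: 9 (1S,4R)-5,8,8-trimethyl-2-oxabicyclo[2.2.2]oct-5-en-3-one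
Product: 10 (1S,4R)-5,8,8-trimethyl-2-oxabicyclo[2.2.2]oct-5-en-3-ol (both epimers at the lactol carbon)
Conditions: iBu2AlH (1.1 equiv), CH2Cl2, −78 °C; aq. potassium sodium tartrate
Reagents that add atoms: none
Why: Partial reduction of the lactone with iBu2AlH stops at the aluminium hemiacetal at low temperature and gives the bridged lactol on work-up; the lactol carbon is a mixture of epimers that converge in step 6.

**Step 6**
Reactants: 10 (1S,4R)-5,8,8-trimethyl-2-oxabicyclo[2.2.2]oct-5-en-3-ol; 11 1-(triphenylphosphoranylidene)propan-2-one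
Product: 13 (3E)-4-[(1R,4S)-4-hydroxy-2,6,6-trimethylcyclohex-2-en-1-yl]but-3-en-2-one, via hydroxy aldehyde 12 (not isolated)
Conditions: 11 (3 equiv), PhMe, 90 °C
Reagents that add atoms: none
Why: Ring–chain tautomerism of the strained bridged lactol frees the C7 aldehyde, which the neutral stabilised ylide converts into the E-enone (Wittig reaction) without touching the epimerisable C6–H, so the cis relation of O3 and C7 from step 3 becomes the (3S,6R) configuration.

**Step 7**
Reactants: 13 (3E)-4-[(1R,4S)-4-hydroxy-2,6,6-trimethylcyclohex-2-en-1-yl]but-3-en-2-one; 14 vinylmagnesium bromide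
Product: 15 (1E)-1-[(1R,4S)-4-hydroxy-2,6,6-trimethylcyclohex-2-en-1-yl]-3-methylpenta-1,4-dien-3-ol (both epimers at the new carbinol carbon)
Conditions: 14 (3 equiv), THF, −40 → 0 °C; aq. NH4Cl
Reagents that add atoms: none
Why: After deprotonation of the ring hydroxyl by the first equivalent, Grignard 1,2-addition to the enone carbonyl gives the tertiary bis-allylic alcohol; its new stereocentre is formed unselectively and is erased in step 9.

**Step 8**
Reactants: 15 (1E)-1-[(1R,4S)-4-hydroxy-2,6,6-trimethylcyclohex-2-en-1-yl]-3-methylpenta-1,4-dien-3-ol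
Product: 16 (1S,4R)-4-[(1E)-3-hydroxy-3-methylpenta-1,4-dien-1-yl]-3,5,5-trimethylcyclohex-2-en-1-yl acetate
Conditions: Ac2O (1.3 equiv), pyridine, 4-(dimethylamino)pyridine (5 mol%), CH2Cl2, 0 °C
Reagents that add atoms: acetic anhydride, CC(=O)OC(C)=O
Why: Acylation is selective for the secondary over the hindered tertiary hydroxyl, and the acetate protects the acid-labile ring allylic alcohol against ionisation in step 9.

**Step 9**
Reactants: 16 (1S,4R)-4-[(1E)-3-hydroxy-3-methylpenta-1,4-dien-1-yl]-3,5,5-trimethylcyclohex-2-en-1-yl acetate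
Product: 17 [(2E,4E)-5-[(1R,4S)-4-acetoxy-2,6,6-trimethylcyclohex-2-en-1-yl]-3-methylpenta-2,4-dien-1-yl]triphenylphosphonium bromide
Conditions: PPh3·HBr (1.05 equiv), CH2Cl2, 0 °C → rt; crystallisation
Reagents that add atoms: triphenylphosphine hydrobromide, Br.c1ccc(cc1)P(c1ccccc1)c1ccccc1
Why: HBr ionises the tertiary bis-allylic alcohol to a pentadienyl cation that PPh3 captures at the unhindered terminus C11 (allylic transposition to the phosphonium salt), giving mainly the 9E salt, which is purified by crystallisation, while the allylic acetate should not ionise in this buffered medium.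

**Step 10**
Reactants: 18 (2E,4E,6E)-2,7-dimethylocta-2,4,6-trienedial; 19 diethyl (cyanomethyl)phosphonate
Product: 20 (2E,4E,6E,8E)-4,9-dimethyl-10-oxodeca-2,4,6,8-tetraenenitrile
Conditions: 19 (1 equiv), NaH, THF, 0 °C; added slowly to 18 (3 equiv), THF/CH2Cl2, −20 → 0 °C
Reagents that add atoms: none
Why: Horner–Wadsworth–Emmons olefination of one aldehyde of the symmetrical dial, used in excess to suppress twofold reaction, should give mainly the E nitrile, with Z isomer and bis-adduct removed at this inexpensive stage.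

**Step 11**
Reactants: 17 [(2E,4E)-5-[(1R,4S)-4-acetoxy-2,6,6-trimethylcyclohex-2-en-1-yl]-3-methylpenta-2,4-dien-1-yl]triphenylphosphonium bromide; 20 (2E,4E,6E,8E)-4,9-dimethyl-10-oxodeca-2,4,6,8-tetraenenitrile
Product: 22 (2E,4E,6E,8E,10E,12E,14E)-15-[(1R,4S)-4-acetoxy-2,6,6-trimethylcyclohex-2-en-1-yl]-4,9,13-trimethylpentadeca-2,4,6,8,10,12,14-heptaenenitrile, via ylide 21 (not isolated)
Conditions: 1,2-epoxybutane (solvent), 60 °C; then heptane, 90 °C
Reagents that add atoms: none
Why: The epoxide scavenges HBr and so generates the semi-stabilised allylic ylide under neutral conditions for a Wittig reaction that forms C11=C12 and spares acetate and nitrile, and the subsequent heating should equilibrate the hindered 11Z isomer to E.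

**Step 12**
Reactants: 22 (2E,4E,6E,8E,10E,12E,14E)-15-[(1R,4S)-4-acetoxy-2,6,6-trimethylcyclohex-2-en-1-yl]-4,9,13-trimethylpentadeca-2,4,6,8,10,12,14-heptaenenitrile
Product: 24 (2E,4E,6E,8E,10E,12E,14E)-15-[(1R,4S)-4-hydroxy-2,6,6-trimethylcyclohex-2-en-1-yl]-4,9,13-trimethylpentadeca-2,4,6,8,10,12,14-heptaenal, via aldimine 23 (not isolated)
Conditions: iBu2AlH (5 equiv), CH2Cl2, −78 → −40 °C; wet SiO2, 0 °C
Reagents that add atoms: water, O
Why: iBu2AlH adds once to the nitrile to give the aluminium aldimine, hydrolysed on wet silica to the aldehyde, and in the same operation cleaves the acetate reductively (nitrile-to-aldehyde reduction), so no oxidant or strong acid meets the allylic 3-hydroxyl.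

**Step 13**
Reactants: 24 (2E,4E,6E,8E,10E,12E,14E)-15-[(1R,4S)-4-hydroxy-2,6,6-trimethylcyclohex-2-en-1-yl]-4,9,13-trimethylpentadeca-2,4,6,8,10,12,14-heptaenal; 25 2-(triphenylphosphoranylidene)propanal
Product: 26 (2E,4E,6E,8E,10E,12E,14E,16E)-17-[(1R,4S)-4-hydroxy-2,6,6-trimethylcyclohex-2-en-1-yl]-2,6,11,15-tetramethylheptadeca-2,4,6,8,10,12,14,16-octaenal, the target
Conditions: 25 (1.5 equiv), PhMe, 80 °C, dark, argon; crystallisation
Reagents that add atoms: none
Why: Wittig reaction with the formyl-stabilised ylide adds the last three carbons and gives the E α-methyl enal directly, and the α-branched product aldehyde reacts with the ylide far more slowly than 24, which limits over-homologation.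

**Compound list**

1 | ethyl 3-methylbut-2-enoate | CCOC(=O)C=C(C)C | starting material
2 | N,N-dimethylformamide dimethyl acetal | COC(OC)N(C)C | starting material
3 | ethyl (4E)-5-(dimethylamino)-3-methylpenta-2,4-dienoate (2E/2Z mixture) | CCOC(=O)C=C(C)/C=C/N(C)C | intermediate
4 | 4-methyl-2H-pyran-2-one | CC1=CC(=O)OC=C1 | intermediate
5 | 3,4-dibromo-4-methyl-3,4-dihydro-2H-pyran-2-one (racemic bromine adduct; its 3,6-dibromo isomer would eliminate to the same product) | CC1(Br)C=COC(=O)C1Br | intermediate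
6 | 3-bromo-4-methyl-2H-pyran-2-one | CC1=C(Br)C(=O)OC=C1 | intermediate
7 | isobutene | CC(C)=C | starting material
8 | (1S,4S)-4-bromo-5,8,8-trimethyl-2-oxabicyclo[2.2.2]oct-5-en-3-one | CC1=C[C@@H](O2)CC(C)(C)[C@@]1(Br)C2=O | intermediate
9 | (1S,4R)-5,8,8-trimethyl-2-oxabicyclo[2.2.2]oct-5-en-3-one | CC1=C[C@@H](O2)CC(C)(C)[C@H]1C2=O | intermediate
10 | (1S,4R)-5,8,8-trimethyl-2-oxabicyclo[2.2.2]oct-5-en-3-ol (both lactol epimers) | CC1=C[C@@H](O2)CC(C)(C)[C@H]1C2O | intermediate
11 | 1-(triphenylphosphoranylidene)propan-2-one | CC(=O)C=P(c1ccccc1)(c1ccccc1)c1ccccc1 | starting material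
12 | (1R,4S)-4-hydroxy-2,6,6-trimethylcyclohex-2-ene-1-carbaldehyde | CC1=C[C@@H](O)CC(C)(C)[C@H]1C=O | intermediate
13 | (3E)-4-[(1R,4S)-4-hydroxy-2,6,6-trimethylcyclohex-2-en-1-yl]but-3-en-2-one, (3S,6R)-3-hydroxy-α-ionone | CC1=C[C@@H](O)CC(C)(C)[C@H]1/C=C/C(C)=O | intermediate
14 | vinylmagnesium bromide | C=C[Mg]Br | starting material
15 | (1E)-1-[(1R,4S)-4-hydroxy-2,6,6-trimethylcyclohex-2-en-1-yl]-3-methylpenta-1,4-dien-3-ol (both carbinol epimers) | CC1=C[C@@H](O)CC(C)(C)[C@H]1/C=C/C(C)(O)C=C | intermediate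
16 | (1S,4R)-4-[(1E)-3-hydroxy-3-methylpenta-1,4-dien-1-yl]-3,5,5-trimethylcyclohex-2-en-1-yl acetate | CC1=C[C@@H](OC(C)=O)CC(C)(C)[C@H]1/C=C/C(C)(O)C=C | intermediate
17 | [(2E,4E)-5-[(1R,4S)-4-acetoxy-2,6,6-trimethylcyclohex-2-en-1-yl]-3-methylpenta-2,4-dien-1-yl]triphenylphosphonium bromide | CC1=C[C@@H](OC(C)=O)CC(C)(C)[C@H]1/C=C/C(C)=C/C[P+](c1ccccc1)(c1ccccc1)c1ccccc1.[Br-] | intermediate
18 | (2E,4E,6E)-2,7-dimethylocta-2,4,6-trienedial | O=C/C(C)=C/C=C/C=C(C)/C=O | starting material
19 | diethyl (cyanomethyl)phosphonate | CCOP(=O)(CC#N)OCC | starting material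
20 | (2E,4E,6E,8E)-4,9-dimethyl-10-oxodeca-2,4,6,8-tetraenenitrile | N#C/C=C/C(C)=C/C=C/C=C(C)/C=O | intermediate
21 | [(2E,4E)-5-[(1R,4S)-4-acetoxy-2,6,6-trimethylcyclohex-2-en-1-yl]-3-methylpenta-2,4-dien-1-ylidene]triphenylphosphorane | CC1=C[C@@H](OC(C)=O)CC(C)(C)[C@H]1/C=C/C(C)=C/C=P(c1ccccc1)(c1ccccc1)c1ccccc1 | intermediate
22 | (2E,4E,6E,8E,10E,12E,14E)-15-[(1R,4S)-4-acetoxy-2,6,6-trimethylcyclohex-2-en-1-yl]-4,9,13-trimethylpentadeca-2,4,6,8,10,12,14-heptaenenitrile | CC1=C[C@@H](OC(C)=O)CC(C)(C)[C@H]1/C=C/C(C)=C/C=C/C(C)=C/C=C/C=C(C)/C=C/C#N | intermediate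
23 | (2E,4E,6E,8E,10E,12E,14E)-15-[(1R,4S)-4-hydroxy-2,6,6-trimethylcyclohex-2-en-1-yl]-4,9,13-trimethylpentadeca-2,4,6,8,10,12,14-heptaen-1-imine (formed as its aluminium derivative) | CC1=C[C@@H](O)CC(C)(C)[C@H]1/C=C/C(C)=C/C=C/C(C)=C/C=C/C=C(C)/C=C/C=N | intermediate
24 | (2E,4E,6E,8E,10E,12E,14E)-15-[(1R,4S)-4-hydroxy-2,6,6-trimethylcyclohex-2-en-1-yl]-4,9,13-trimethylpentadeca-2,4,6,8,10,12,14-heptaenal | CC1=C[C@@H](O)CC(C)(C)[C@H]1/C=C/C(C)=C/C=C/C(C)=C/C=C/C=C(C)/C=C/C=O | intermediate
25 | 2-(triphenylphosphoranylidene)propanal | CC(C=O)=P(c1ccccc1)(c1ccccc1)c1ccccc1 | starting material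
26 | (2E,4E,6E,8E,10E,12E,14E,16E)-17-[(1R,4S)-4-hydroxy-2,6,6-trimethylcyclohex-2-en-1-yl]-2,6,11,15-tetramethylheptadeca-2,4,6,8,10,12,14,16-octaenal | CC1=C[C@@H](O)CC(C)(C)[C@H]1/C=C/C(C)=C/C=C/C(C)=C/C=C/C=C(C)/C=C/C=C(\C)C=O | target

**Step count and risks**

Total step count: 13. Longest linear sequence: 12 steps (steps 1–9 and 11–13; step 10 is a one-step side branch).

The three steps most likely to fail:

- **Step 3.** The Lewis acid holds the diene at a single oxygen, so facial discrimination may be poor; isobutene may also oligomerise cationically, or the cycloaddition may be too slow at a temperature that is safe against CO2 loss. The fallback uses known chemistry and sets out from 6 and 7. They are combined without catalyst at 10–12 kbar (CH2Cl2, 40 °C) to give the racemic bridged bromolactone F1. Bu3SnH with azobis(isobutyronitrile) gives the racemic lactone F2, iBu2AlH the racemic lactol F3, and Wittig reaction with 11 the racemic cis-hydroxy enone F4. Acylation of F4 with (1S)-(−)-camphanic chloride (pyridine, CH2Cl2) gives the diastereomeric camphanate of the (3S,6R) alcohol F5 and the camphanate of the (3R,6S) alcohol F6, which are separated by crystallisation or chromatography. K2CO3 in MeOH on F5 returns to the route at 13.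

- **Step 2.** Bromine may attack C5 as well as C3, or brominate twice, so that the 3-bromo compound is not obtained cleanly. The fallback sets out from 1 and places the bromine before the ring is built. Br2 in CH2Cl2 gives ethyl 2,3-dibromo-3-methylbutanoate F7, and Et3N eliminates HBr to ethyl 2-bromo-3-methylbut-2-enoate F8. Condensation with 2 (neat, 120 °C) gives the bromo dienamino ester F9, and the acid treatment of step 1 closes it to 6, where the route is rejoined.

- **Step 6.** Olefination of the hindered, masked aldehyde by the weakly nucleophilic keto ylide may be slow, and long heating may cause epimerisation at C6 or migration of the ring double bond into conjugation. The fallback sets out from 10. The more reactive ylide Ph3P=CHCO2Et (PhMe, 60 °C) gives the hydroxy enoate F10, MeNH(OMe)·HCl with iPrMgCl (THF, −20 °C) converts it into the Weinreb amide F11, and MeMgBr (THF, 0 °C) gives 13.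

**Further compounds**

F1 | step 3 | racemic 4-bromo-5,8,8-trimethyl-2-oxabicyclo[2.2.2]oct-5-en-3-one (both enantiomers) | CC1=C[C@@H](O2)CC(C)(C)[C@@]1(Br)C2=O.CC1=C[C@H](O2)CC(C)(C)[C@]1(Br)C2=O
F2 | step 3 | racemic 5,8,8-trimethyl-2-oxabicyclo[2.2.2]oct-5-en-3-one (both enantiomers) | CC1=C[C@@H](O2)CC(C)(C)[C@H]1C2=O.CC1=C[C@H](O2)CC(C)(C)[C@@H]1C2=O
F3 | step 3 | racemic 5,8,8-trimethyl-2-oxabicyclo[2.2.2]oct-5-en-3-ol (both enantiomers, lactol epimers) | CC1=C[C@@H](O2)CC(C)(C)[C@H]1C2O.CC1=C[C@H](O2)CC(C)(C)[C@@H]1C2O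
F4 | step 3 | racemic cis-(3E)-4-(4-hydroxy-2,6,6-trimethylcyclohex-2-en-1-yl)but-3-en-2-one (both enantiomers) | CC1=C[C@@H](O)CC(C)(C)[C@H]1/C=C/C(C)=O.CC1=C[C@H](O)CC(C)(C)[C@@H]1/C=C/C(C)=O
F5 | step 3 | (1S,4R)-3,5,5-trimethyl-4-[(1E)-3-oxobut-1-en-1-yl]cyclohex-2-en-1-yl (1S,4R)-4,7,7-trimethyl-3-oxo-2-oxabicyclo[2.2.1]heptane-1-carboxylate | CC1=C[C@@H](OC(=O)[C@@]23CC[C@@](C)(C(=O)O2)C3(C)C)CC(C)(C)[C@H]1/C=C/C(C)=O
F6 | step 3 | (1R,4S)-3,5,5-trimethyl-4-[(1E)-3-oxobut-1-en-1-yl]cyclohex-2-en-1-yl (1S,4R)-4,7,7-trimethyl-3-oxo-2-oxabicyclo[2.2.1]heptane-1-carboxylate | CC1=C[C@H](OC(=O)[C@@]23CC[C@@](C)(C(=O)O2)C3(C)C)CC(C)(C)[C@@H]1/C=C/C(C)=O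
F7 | step 2 | ethyl 2,3-dibromo-3-methylbutanoate (racemic) | CCOC(=O)C(Br)C(C)(C)Br
F8 | step 2 | ethyl 2-bromo-3-methylbut-2-enoate | CCOC(=O)C(Br)=C(C)C
F9 | step 2 | ethyl (4E)-2-bromo-5-(dimethylamino)-3-methylpenta-2,4-dienoate (2E/2Z mixture) | CCOC(=O)C(Br)=C(C)/C=C/N(C)C
F10 | step 6 | ethyl (2E)-3-[(1R,4S)-4-hydroxy-2,6,6-trimethylcyclohex-2-en-1-yl]prop-2-enoate | CC1=C[C@@H](O)CC(C)(C)[C@H]1/C=C/C(=O)OCC
F11 | step 6 | (2E)-3-[(1R,4S)-4-hydroxy-2,6,6-trimethylcyclohex-2-en-1-yl]-N-methoxy-N-methylprop-2-enamide | CC1=C[C@@H](O)CC(C)(C)[C@H]1/C=C/C(=O)N(C)OC
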